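**Plan**

1. Retrosynthetic cuts: the C6–O ester bond of the alkaloid (made with inversion), the ester between the 2-methyl-enoate carboxyl and the hydroxyethyl arm, and, once C4–CH3 is traced back to C4=O, C6–O to C6=CH2 and N–CH3 to N–Boc, the two ring bonds C7–C7a and C4a–C5.
2. Enabling feature: in the cyclopenta[c]pyridine core (C1, N2, C3, C4, C4a, C5, C6, C7, C7a) the five-membered ring is the fusion bond C4a–C7a spanned by C5–C6(O)–C7(CH3). With C6 carrying a methylene this is a methyl-trimethylenemethane laid across the α,β-bond of a piperidin-3-one enone whose carbonyl is C4.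
3. Forward order: the piperidine ring is bought, the cyclopentane is annulated in step 2, then C4 and C6 are adjusted (steps 3–7). The C10 chain is oxidised out of geranyl acetate, joined first to the silyl-protected cyclohexane diol (step 12) and last to the alkaloid (step 15).
4. Stereochemistry: C7a/C4a from the chiral Pd–phosphoramidite and the cis-fusing ring closure; C7 by equilibration next to the C6 ketone; C4 by convex-face hydrogenation; C6 by convex hydride delivery, then Mitsunobu inversion.
5. Both E-alkenes come from geranyl acetate; the trans relation of the two cyclohexane oxygens comes from axial enolate addition to 4-silyloxycyclohexanone.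

Key step: step 2

Assumption: the cyclohexane unit is built as drawn in the target (tertiary and secondary hydroxyl trans, side chain cis to the secondary hydroxyl); 6 is drawn as the C7 epimer with the methyl on the convex face, and any other C7 epimer follows the same steps and merges at 9; the phosphoramidite antipode is the one that leads to (7aR)-6.

**Route**

Step 1
Reactants: 1 2-bromoallyltrimethylsilane
Product: 4 3-[(trimethylsilyl)methyl]but-3-en-2-yl acetate, via vinyllithium 2 (not isolated), via lithium alkoxide 3 (not isolated)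
Conditions: t-BuLi (2 equiv), Et2O, −78 °C; CH3CHO, −78 °C; Ac2O, −78 °C → rt
Reagents that add atoms: acetaldehyde, CC=O; acetic anhydride, CC(=O)OC(C)=O
Why: Bromine–lithium exchange gives the vinyllithium, which adds 1,2 to acetaldehyde, and the lithium alkoxide is O-acylated in the same flask; the carbinol centre is racemic and is erased when palladium ionises the acetate in step 2.

Step 2
Reactants: 5 tert-butyl 3-oxo-3,6-dihydropyridine-1(2H)-carboxylate; 4 3-[(trimethylsilyl)methyl]but-3-en-2-yl acetate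
Product: 6 tert-butyl (4aS,7R,7aR)-7-methyl-6-methylidene-4-oxooctahydro-2H-cyclopenta[c]pyridine-2-carboxylate
Conditions: Pd(dba)2 (5 mol %), bis(2-naphthyl)pyrrolidine BINOL-phosphoramidite (10 mol %, single antipode), 4 (1.5 equiv), toluene, 0 → 45 °C
Reagents that add atoms: none
Why: Pd(0) ionises the allylic acetate and acetate-induced desilylation gives the zwitterionic Pd–trimethylenemethane complex, which equilibrates to the isomer with carbanion character on the methyl-bearing terminus; this carbon adds to the enone β-carbon (C7–C7a) and the enolate carbon then attacks the cationic π-allylpalladium (C4a–C5), releasing Pd(0). The closest known reaction type is the palladium-catalysed trimethylenemethane [3+2] cycloaddition of substituted 2-(silylmethyl)allyl acetates with cyclic enones, run here with a chiral phosphoramidite. The cyclopentane closes by intramolecular C-allylation of the enolate at a terminus of the 2-substituted π-allyl (Michael-initiated ring closure), which leaves C6 as the exocyclic methylene. C7a is set by ligand-controlled face selection in the Michael step, C4a follows because the tethered allyl can only reach the enolate on the same face (cis fusion), and the C7 methyl should prefer the convex orientation anti to C1, any 7-epimer being corrected at step 4. The step needs regioselectivity (methyl-bearing carbon to C7a), secured by charge localisation at the more substituted TMM terminus, and 1,4- over 1,2-selectivity, secured by the soft nucleophile and the unhindered β-position of the enone.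

Step 3
Reactants: 6 tert-butyl (4aS,7R,7aR)-7-methyl-6-methylidene-4-oxooctahydro-2H-cyclopenta[c]pyridine-2-carboxylate
Product: 7 tert-butyl (4aS,7R,7aR)-4-hydroxy-7-methyl-6-methylidene-4-[(trimethylsilyl)methyl]octahydro-2H-cyclopenta[c]pyridine-2-carboxylate (C4 carbinol epimers, both usable)
Conditions: Me3SiCH2MgCl, anhydrous CeCl3, THF, −78 → 0 °C; aq NH4Cl
Reagents that add atoms: (trimethylsilyl)methylmagnesium chloride, C[Si](C)(C)C[Mg]Cl
Why: Cerium-assisted 1,2-addition to the only ketone (first half of a Peterson olefination) proceeds without enolisation, so C4a is not epimerised and the carbamate is untouched; the new C4 centre is inconsequential because both epimers eliminate to the same alkene.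

Step 4
Reactants: 7 tert-butyl (4aS,7R,7aR)-4-hydroxy-7-methyl-6-methylidene-4-[(trimethylsilyl)methyl]octahydro-2H-cyclopenta[c]pyridine-2-carboxylate
Product: 9 tert-butyl (4aS,7R,7aS)-4-hydroxy-7-methyl-6-oxo-4-[(trimethylsilyl)methyl]octahydro-2H-cyclopenta[c]pyridine-2-carboxylate, via spiro ozonide 8 (not isolated)
Conditions: O3, CH2Cl2, −78 °C; Me2S, −78 °C → rt; aqueous wash; DBU (cat.), CH2Cl2, rt
Reagents that add atoms: ozone, [O-][O+]=O
Why: Ozonolysis of the only alkene with reductive work-up unmasks the C6 ketone, and the amine base then equilibrates C7, now α to a carbonyl, to the more stable epimer with the methyl trans to C1 on the convex face.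

Step 5
Reactants: 9 tert-butyl (4aS,7R,7aS)-4-hydroxy-7-methyl-6-oxo-4-[(trimethylsilyl)methyl]octahydro-2H-cyclopenta[c]pyridine-2-carboxylate
Product: 10 tert-butyl (4aS,7R,7aS)-7-methyl-4-methylidene-6-oxooctahydro-2H-cyclopenta[c]pyridine-2-carboxylate
Conditions: 48% aq HF, MeCN, 0 °C → rt
Reagents that add atoms: none
Why: Acid-promoted Peterson elimination of the tertiary β-hydroxysilane gives only the exocyclic alkene, avoiding the endocyclic isomers of a plain alcohol dehydration, under conditions that the Boc group and the ketone tolerate.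

Step 6
Reactants: 10 tert-butyl (4aS,7R,7aS)-7-methyl-4-methylidene-6-oxooctahydro-2H-cyclopenta[c]pyridine-2-carboxylate
Product: 11 tert-butyl (4S,4aR,7R,7aS)-4,7-dimethyl-6-oxooctahydro-2H-cyclopenta[c]pyridine-2-carboxylate
Conditions: H2 (1 atm), 10% Pd/C, EtOAc, rt
Reagents that add atoms: none
Why: Heterogeneous hydrogenation of the 1,1-disubstituted alkene should deliver hydrogen to the face of the ring-fusion hydrogens, anti to the C4a–C5 bond of the folded cis-bicycle, so that C4 becomes S with the methyl cis to C5.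

Step 7
Reactants: 11 tert-butyl (4S,4aR,7R,7aS)-4,7-dimethyl-6-oxooctahydro-2H-cyclopenta[c]pyridine-2-carboxylate
Product: 13 (4S,4aR,6R,7R,7aS)-2,4,7-trimethyloctahydro-1H-cyclopenta[c]pyridin-6-ol, via carbamate alcohol 12 (not isolated)
Conditions: LiAlH4 (excess), THF, −78 → 0 °C, then reflux; Fieser work-up
Reagents that add atoms: none
Why: LiAlH4 first reduces the ketone, the small hydride entering from the convex face (the concave face is screened by the piperidine ring, and small hydrides add syn to an α-methyl in cyclopentanones) to give the 6R alcohol with the hydroxyl trans to the 7-methyl, and on heating reduces the tert-butyl carbamate to N-methyl.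

Step 8
Reactants: 14 geranyl acetate
Product: 15 (2E,6E)-8-hydroxy-3,7-dimethylocta-2,6-dien-1-yl acetate
Conditions: SeO2 (cat.), t-BuOOH, salicylic acid (cat.), CH2Cl2, rt
Reagents that add atoms: selenium dioxide, O=[Se]=O (catalytic oxygen carrier); tert-butyl hydroperoxide, CC(C)(C)OO (stoichiometric oxygen source)
Why: The SeO2/TBHP allylic oxidation (ene reaction then [2,3]-shift) is selective for the E-methyl of the electron-rich terminal alkene, the 2,3-alkene being deactivated by the allylic acetate; any over-oxidised enal is the intermediate of step 9 and converges there.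

Step 9
Reactants: 15 (2E,6E)-8-hydroxy-3,7-dimethylocta-2,6-dien-1-yl acetate
Product: 17 (2E,6E)-8-acetoxy-2,6-dimethylocta-2,6-dienoic acid, via enal 16 (not isolated)
Conditions: TEMPO (cat.), PhI(OAc)2, CH2Cl2, rt; then t-BuOH/H2O, 2-methylbut-2-ene, NaClO2, NaH2PO4, 0 °C → rt
Reagents that add atoms: sodium chlorite, [Na+].[O-]Cl=O
Why: TEMPO/PhI(OAc)2 oxidises the allylic alcohol to the enal without touching alkenes or acetate, and Pinnick oxidation takes it to the acid with the E geometry retained.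

Step 10
Reactants: 18 4-[(tert-butyldimethylsilyl)oxy]cyclohexan-1-one
Product: 19 ethyl 2-{4-[(tert-butyldimethylsilyl)oxy]-1-hydroxycyclohexyl}acetate (1-OH trans to 4-OTBS, CH2CO2Et cis to OTBS)
Conditions: LDA, EtOAc, THF, −78 °C; then 18, −78 °C; aq NH4Cl at −78 °C; chromatography
Reagents that add atoms: ethyl acetate, CCOC(C)=O
Why: Kinetic aldol addition of the lithium enolate of ethyl acetate, in which axial attack of the small nucleophile on the chair with equatorial OTBS is expected to place the carbon chain cis and the new hydroxyl trans to the silyloxy group; the equatorial-attack isomer is removed by chromatography.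

Step 11
Reactants: 19 ethyl 2-{4-[(tert-butyldimethylsilyl)oxy]-1-hydroxycyclohexyl}acetate
Product: 20 4-[(tert-butyldimethylsilyl)oxy]-1-(2-hydroxyethyl)cyclohexan-1-ol (1-OH trans to 4-OTBS)
Conditions: LiAlH4, THF, 0 °C; Fieser work-up
Reagents that add atoms: none
Why: Hydride reduction of the ester to the primary alcohol at 0 °C leaves the silyl ether and both ring stereocentres untouched.

Step 12
Reactants: 17 (2E,6E)-8-acetoxy-2,6-dimethylocta-2,6-dienoic acid; 20 4-[(tert-butyldimethylsilyl)oxy]-1-(2-hydroxyethyl)cyclohexan-1-ol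
Product: 21 2-{4-[(tert-butyldimethylsilyl)oxy]-1-hydroxycyclohexyl}ethyl (2E,6E)-8-acetoxy-2,6-dimethylocta-2,6-dienoate
Conditions: DIC, DMAP (cat.), CH2Cl2, 0 °C → rt
Reagents that add atoms: none
Why: Steglich esterification acylates only the primary hydroxyl of 20, the tertiary hydroxyl being inert and the secondary one already silylated.

Step 13
Reactants: 21 2-{4-[(tert-butyldimethylsilyl)oxy]-1-hydroxycyclohexyl}ethyl (2E,6E)-8-acetoxy-2,6-dimethylocta-2,6-dienoate
Product: 22 2-{4-[(tert-butyldimethylsilyl)oxy]-1-hydroxycyclohexyl}ethyl (2E,6E)-8-hydroxy-2,6-dimethylocta-2,6-dienoate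
Conditions: K2CO3 (cat.), MeOH, 0 °C
Reagents that add atoms: none
Why: Base-catalysed methanolysis (transesterification) cleaves the unhindered allylic acetate much faster than the conjugated, α-methyl-substituted enoate, and the TBS ether is stable to carbonate.

Step 14
Reactants: 22 2-{4-[(tert-butyldimethylsilyl)oxy]-1-hydroxycyclohexyl}ethyl (2E,6E)-8-hydroxy-2,6-dimethylocta-2,6-dienoate
Product: 24 (2E,6E)-8-(2-{4-[(tert-butyldimethylsilyl)oxy]-1-hydroxycyclohexyl}ethoxy)-3,7-dimethyl-8-oxoocta-2,6-dienoic acid, via enal 23 (not isolated)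
Conditions: TEMPO (cat.), PhI(OAc)2, CH2Cl2, rt; then t-BuOH/H2O, 2-methylbut-2-ene, NaClO2, NaH2PO4, 0 °C → rt
Reagents that add atoms: sodium chlorite, [Na+].[O-]Cl=O
Why: TEMPO/PhI(OAc)2 then Pinnick oxidation converts the allylic alcohol to the 3-methyl-2-enoic acid without E/Z isomerisation, the tertiary alcohol, silyl ether and enoate ester being inert to both oxidants.

Step 15
Reactants: 13 (4S,4aR,6R,7R,7aS)-2,4,7-trimethyloctahydro-1H-cyclopenta[c]pyridin-6-ol; 24 (2E,6E)-8-(2-{4-[(tert-butyldimethylsilyl)oxy]-1-hydroxycyclohexyl}ethoxy)-3,7-dimethyl-8-oxoocta-2,6-dienoic acid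
Product: 25 1-(2-{4-[(tert-butyldimethylsilyl)oxy]-1-hydroxycyclohexyl}ethyl) 8-[(4S,4aR,6S,7R,7aS)-2,4,7-trimethyloctahydro-1H-cyclopenta[c]pyridin-6-yl] (2E,6E)-2,6-dimethylocta-2,6-dienedioate
Conditions: PPh3, DIAD, THF, 0 °C → rt
Reagents that add atoms: none
Why: Mitsunobu esterification, in which the carboxylate displaces the C6 oxyphosphonium by SN2 and so inverts 6R to 6S (ester on the convex face, cis to the 7-methyl); the tertiary alcohol cannot be activated and the tertiary amine is tolerated.

Step 16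
Reactants: 25 1-(2-{4-[(tert-butyldimethylsilyl)oxy]-1-hydroxycyclohexyl}ethyl) 8-[(4S,4aR,6S,7R,7aS)-2,4,7-trimethyloctahydro-1H-cyclopenta[c]pyridin-6-yl] (2E,6E)-2,6-dimethylocta-2,6-dienedioate
Product: 26 1-[2-(1,4-dihydroxycyclohexyl)ethyl] 8-[(4S,4aR,6S,7R,7aS)-2,4,7-trimethyloctahydro-1H-cyclopenta[c]pyridin-6-yl] (2E,6E)-2,6-dimethylocta-2,6-dienedioate (hydroxyls trans), the target
Conditions: HF·pyridine, pyridine/THF, 0 °C → rt; aq NaHCO3
Reagents that add atoms: none
Why: Fluoride-mediated cleavage of the secondary TBS ether under buffered conditions that leave both enoate esters, the tertiary alcohol and the amine untouched.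

**Compound list**

1 | 2-bromoallyltrimethylsilane | C=C(Br)C[Si](C)(C)C | starting material
2 | [3-(trimethylsilyl)prop-1-en-2-yl]lithium | [Li]C(=C)C[Si](C)(C)C | intermediate
3 | lithium 3-[(trimethylsilyl)methyl]but-3-en-2-olate | CC(O[Li])C(=C)C[Si](C)(C)C | intermediate
4 | 3-[(trimethylsilyl)methyl]but-3-en-2-yl acetate (racemic) | CC(OC(C)=O)C(=C)C[Si](C)(C)C | intermediate
5 | tert-butyl 3-oxo-3,6-dihydropyridine-1(2H)-carboxylate | O=C1C=CCN(C(=O)OC(C)(C)C)C1 | starting material
6 | tert-butyl (4aS,7R,7aR)-7-methyl-6-methylidene-4-oxooctahydro-2H-cyclopenta[c]pyridine-2-carboxylate | C=C1C[C@H]2[C@H](CN(C(=O)OC(C)(C)C)CC2=O)[C@H]1C | intermediate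
7 | tert-butyl (4aS,7R,7aR)-4-hydroxy-7-methyl-6-methylidene-4-[(trimethylsilyl)methyl]octahydro-2H-cyclopenta[c]pyridine-2-carboxylate (C4 epimers) | C=C1C[C@H]2[C@H](CN(C(=O)OC(C)(C)C)CC2(O)C[Si](C)(C)C)[C@H]1C | intermediate
8 | spiro ozonide (1,2,4-trioxolane at C6) of 7, (4aS,7R,7aS) | C14(OOCO4)C[C@H]2[C@H](CN(C(=O)OC(C)(C)C)CC2(O)C[Si](C)(C)C)[C@H]1C | intermediate
9 | tert-butyl (4aS,7R,7aS)-4-hydroxy-7-methyl-6-oxo-4-[(trimethylsilyl)methyl]octahydro-2H-cyclopenta[c]pyridine-2-carboxylate | O=C1C[C@H]2[C@H](CN(C(=O)OC(C)(C)C)CC2(O)C[Si](C)(C)C)[C@H]1C | intermediate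
10 | tert-butyl (4aS,7R,7aS)-7-methyl-4-methylidene-6-oxooctahydro-2H-cyclopenta[c]pyridine-2-carboxylate | O=C1C[C@H]2[C@H](CN(C(=O)OC(C)(C)C)CC2=C)[C@H]1C | intermediate
11 | tert-butyl (4S,4aR,7R,7aS)-4,7-dimethyl-6-oxooctahydro-2H-cyclopenta[c]pyridine-2-carboxylate | O=C1C[C@H]2[C@H](CN(C(=O)OC(C)(C)C)C[C@H]2C)[C@H]1C | intermediate
12 | tert-butyl (4S,4aR,6R,7R,7aS)-6-hydroxy-4,7-dimethyloctahydro-2H-cyclopenta[c]pyridine-2-carboxylate (as its aluminium alkoxide) | O[C@@H]1C[C@H]2[C@H](CN(C(=O)OC(C)(C)C)C[C@H]2C)[C@H]1C | intermediate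
13 | (4S,4aR,6R,7R,7aS)-2,4,7-trimethyloctahydro-1H-cyclopenta[c]pyridin-6-ol (6-OH trans to 7-CH3) | O[C@@H]1C[C@H]2[C@H](CN(C)C[C@H]2C)[C@H]1C | intermediate
14 | geranyl acetate, (2E)-3,7-dimethylocta-2,6-dien-1-yl acetate | C/C(=C\COC(C)=O)CCC=C(C)C | starting material
15 | (2E,6E)-8-hydroxy-3,7-dimethylocta-2,6-dien-1-yl acetate | C/C(=C\COC(C)=O)CC/C=C(\C)CO | intermediate
16 | (2E,6E)-3,7-dimethyl-8-oxoocta-2,6-dien-1-yl acetate | C/C(=C\COC(C)=O)CC/C=C(\C)C=O | intermediate
17 | (2E,6E)-8-acetoxy-2,6-dimethylocta-2,6-dienoic acid | C/C(=C\COC(C)=O)CC/C=C(\C)C(=O)O | intermediate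
18 | 4-[(tert-butyldimethylsilyl)oxy]cyclohexan-1-one | O=C1CCC(O[Si](C)(C)C(C)(C)C)CC1 | starting material
19 | ethyl 2-{4-[(tert-butyldimethylsilyl)oxy]-1-hydroxycyclohexyl}acetate (1-OH trans to 4-OTBS) | CCOC(=O)C[C@]1(O)CC[C@H](O[Si](C)(C)C(C)(C)C)CC1 | intermediate
20 | 4-[(tert-butyldimethylsilyl)oxy]-1-(2-hydroxyethyl)cyclohexan-1-ol (1-OH trans to 4-OTBS) | OCC[C@]1(O)CC[C@H](O[Si](C)(C)C(C)(C)C)CC1 | intermediate
21 | 2-{4-[(tert-butyldimethylsilyl)oxy]-1-hydroxycyclohexyl}ethyl (2E,6E)-8-acetoxy-2,6-dimethylocta-2,6-dienoate | C/C(=C\COC(C)=O)CC/C=C(\C)C(=O)OCC[C@]1(O)CC[C@H](O[Si](C)(C)C(C)(C)C)CC1 | intermediate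
22 | 2-{4-[(tert-butyldimethylsilyl)oxy]-1-hydroxycyclohexyl}ethyl (2E,6E)-8-hydroxy-2,6-dimethylocta-2,6-dienoate | C/C(=C\CO)CC/C=C(\C)C(=O)OCC[C@]1(O)CC[C@H](O[Si](C)(C)C(C)(C)C)CC1 | intermediate
23 | 2-{4-[(tert-butyldimethylsilyl)oxy]-1-hydroxycyclohexyl}ethyl (2E,6E)-2,6-dimethyl-8-oxoocta-2,6-dienoate | C/C(=C\C=O)CC/C=C(\C)C(=O)OCC[C@]1(O)CC[C@H](O[Si](C)(C)C(C)(C)C)CC1 | intermediate
24 | (2E,6E)-8-(2-{4-[(tert-butyldimethylsilyl)oxy]-1-hydroxycyclohexyl}ethoxy)-3,7-dimethyl-8-oxoocta-2,6-dienoic acid | C/C(=C\C(=O)O)CC/C=C(\C)C(=O)OCC[C@]1(O)CC[C@H](O[Si](C)(C)C(C)(C)C)CC1 | intermediate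
25 | 1-(2-{4-[(tert-butyldimethylsilyl)oxy]-1-hydroxycyclohexyl}ethyl) 8-[(4S,4aR,6S,7R,7aS)-2,4,7-trimethyloctahydro-1H-cyclopenta[c]pyridin-6-yl] (2E,6E)-2,6-dimethylocta-2,6-dienedioate | C/C(=C\C(=O)O[C@H]1C[C@H]2[C@H](CN(C)C[C@H]2C)[C@H]1C)CC/C=C(\C)C(=O)OCC[C@]1(O)CC[C@H](O[Si](C)(C)C(C)(C)C)CC1 | intermediate
26 | 1-[2-(1,4-dihydroxycyclohexyl)ethyl] 8-[(4S,4aR,6S,7R,7aS)-2,4,7-trimethyloctahydro-1H-cyclopenta[c]pyridin-6-yl] (2E,6E)-2,6-dimethylocta-2,6-dienedioate (cyclohexane hydroxyls trans) | C/C(=C\C(=O)O[C@H]1C[C@H]2[C@H](CN(C)C[C@H]2C)[C@H]1C)CC/C=C(\C)C(=O)OCC[C@]1(O)CC[C@H](O)CC1 | target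

**Count**

Total steps: 16. Longest linear sequence: 9 steps (steps 1–7, 15 and 16, from 1).

**The three steps most likely to fail**

Step 2. The basic Pd–TMM zwitterion may be protonated by the acidic N–CH2–C(=O) methylene of 5 (donor lost by protodesilylation), turnover on an unactivated cyclic enone may be slow, and the ligand may discriminate the enone faces poorly. The fallback keeps the cycloaddition but takes enantiocontrol from a resolution instead of the catalyst. From 4 and 5 the reaction is run with the achiral and most active catalyst, Pd(OAc)2/P(O-i-Pr)3 in refluxing THF, which gives 6 as a racemate, that is together with tert-butyl (4aR,7S,7aS)-7-methyl-6-methylidene-4-oxooctahydro-2H-cyclopenta[c]pyridine-2-carboxylate F1. Steps 3–7 are applied unchanged and produce, beside 7–13, the mirror-image β-hydroxysilane F2, the mirror-image spiro ozonide F3, the mirror-image keto silane F4, the mirror-image methylene ketone F5, the mirror-image dimethyl ketone F6, the mirror-image carbamate alcohol F7 and the mirror-image amino alcohol F8. The racemic amine is resolved by fractional crystallisation from ethanol of the hydrogen di-p-toluoyltartrate salt of 13 F9 (the acid is taken as whichever enantiomer crystallises with 13), and aqueous NaOH liberates 13, where the route is rejoined.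

Step 10. Facial selectivity of the enolate addition may be low because both chairs of the silyloxy ketone are populated, so that too little of the isomer with the hydroxyl trans to OTBS forms. The fallback builds the side chain through an epoxide. From 18, dimethylsulfonium methylide (Me3S+ I−, n-BuLi, THF, 0 °C; Corey–Chaykovsky), a reagent known to deliver its methylene carbon axially to cyclohexanones, gives 6-[(tert-butyldimethylsilyl)oxy]-1-oxaspiro[2.5]octane F10 with the epoxide oxygen trans to OTBS. Copper-catalysed opening at the epoxide CH2 with vinylmagnesium bromide (CuI, THF, −30 °C) gives 1-allyl-4-[(tert-butyldimethylsilyl)oxy]cyclohexan-1-ol F11. Ozonolysis (O3, CH2Cl2, −78 °C; Me2S) gives 2-{4-[(tert-butyldimethylsilyl)oxy]-1-hydroxycyclohexyl}acetaldehyde F12, which NaBH4 in MeOH reduces to 20, where the route is rejoined.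

Step 15. The activated C6 oxyphosphonium may undergo E2 elimination, and SN2 attack at a carbon flanked by the 7-methyl group may be slow, made worse by ammonium carboxylate formation. The fallback avoids substitution at C6. From 11, K-Selectride (THF, −78 °C), a bulky hydride that should attack the cyclopentanone anti to the adjacent 7-methyl, is expected to give tert-butyl (4S,4aR,6S,7R,7aS)-6-hydroxy-4,7-dimethyloctahydro-2H-cyclopenta[c]pyridine-2-carboxylate F13. LiAlH4 in refluxing THF then gives (4S,4aR,6S,7R,7aS)-2,4,7-trimethyloctahydro-1H-cyclopenta[c]pyridin-6-ol F14, with the hydroxyl already in the target configuration. Acid 24 is converted with 2,4,6-trichlorobenzoyl chloride and Et3N into its 2,4,6-trichlorobenzoic mixed anhydride F15, which acylates the amino alcohol with retention (DMAP, toluene; Yamaguchi esterification) to give 25, where the route is rejoined.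

**Further compounds**

F1 | step 2 | tert-butyl (4aR,7S,7aS)-7-methyl-6-methylidene-4-oxooctahydro-2H-cyclopenta[c]pyridine-2-carboxylate (enantiomer of 6) | C=C1C[C@@H]2[C@@H](CN(C(=O)OC(C)(C)C)CC2=O)[C@@H]1C
F2 | step 2 | enantiomer of 7 (β-hydroxysilane, C4 epimers) | C=C1C[C@@H]2[C@@H](CN(C(=O)OC(C)(C)C)CC2(O)C[Si](C)(C)C)[C@@H]1C
F3 | step 2 | enantiomer of 8 (spiro ozonide) | C14(OOCO4)C[C@@H]2[C@@H](CN(C(=O)OC(C)(C)C)CC2(O)C[Si](C)(C)C)[C@@H]1C
F4 | step 2 | enantiomer of 9 (keto silane) | O=C1C[C@@H]2[C@@H](CN(C(=O)OC(C)(C)C)CC2(O)C[Si](C)(C)C)[C@@H]1C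
F5 | step 2 | enantiomer of 10 (methylene ketone) | O=C1C[C@@H]2[C@@H](CN(C(=O)OC(C)(C)C)CC2=C)[C@@H]1C
F6 | step 2 | enantiomer of 11 (dimethyl ketone) | O=C1C[C@@H]2[C@@H](CN(C(=O)OC(C)(C)C)C[C@@H]2C)[C@@H]1C
F7 | step 2 | enantiomer of 12 (carbamate alcohol) | O[C@H]1C[C@@H]2[C@@H](CN(C(=O)OC(C)(C)C)C[C@@H]2C)[C@@H]1C
F8 | step 2 | (4R,4aS,6S,7S,7aR)-2,4,7-trimethyloctahydro-1H-cyclopenta[c]pyridin-6-ol (enantiomer of 13) | O[C@H]1C[C@@H]2[C@@H](CN(C)C[C@@H]2C)[C@@H]1C
F9 | step 2 | hydrogen di-p-toluoyltartrate salt of 13 (hand of the tartrate not drawn) | O[C@@H]1C[C@H]2[C@H](C[NH+](C)C[C@H]2C)[C@H]1C.OC(=O)C(OC(=O)c1ccc(C)cc1)C(OC(=O)c1ccc(C)cc1)C(=O)[O-]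
F10 | step 10 | 6-[(tert-butyldimethylsilyl)oxy]-1-oxaspiro[2.5]octane (epoxide O trans to OTBS) | O1C[C@@]12CC[C@H](O[Si](C)(C)C(C)(C)C)CC2
F11 | step 10 | 1-allyl-4-[(tert-butyldimethylsilyl)oxy]cyclohexan-1-ol (1-OH trans to 4-OTBS) | C=CC[C@]1(O)CC[C@H](O[Si](C)(C)C(C)(C)C)CC1
F12 | step 10 | 2-{4-[(tert-butyldimethylsilyl)oxy]-1-hydroxycyclohexyl}acetaldehyde (1-OH trans to 4-OTBS) | O=CC[C@]1(O)CC[C@H](O[Si](C)(C)C(C)(C)C)CC1
F13 | step 15 | tert-butyl (4S,4aR,6S,7R,7aS)-6-hydroxy-4,7-dimethyloctahydro-2H-cyclopenta[c]pyridine-2-carboxylate | O[C@H]1C[C@H]2[C@H](CN(C(=O)OC(C)(C)C)C[C@H]2C)[C@H]1C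
F14 | step 15 | (4S,4aR,6S,7R,7aS)-2,4,7-trimethyloctahydro-1H-cyclopenta[c]pyridin-6-ol | O[C@H]1C[C@H]2[C@H](CN(C)C[C@H]2C)[C@H]1C
F15 | step 15 | mixed anhydride of 24 with 2,4,6-trichlorobenzoic acid | C/C(=C\C(=O)OC(=O)c1c(Cl)cc(Cl)cc1Cl)CC/C=C(\C)C(=O)OCC[C@]1(O)CC[C@H](O[Si](C)(C)C(C)(C)C)CC1
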